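**Plan**
- Target read as 7β‑acetoxy‑labd‑13E‑ene‑8β,15‑diol (5S,7S,8R,9R,10S): a normal‑series labdane whose C7/C8 cis‑diol sits on the hindered β face, syn to the C‑10 methyl.
- Retrosynthetic cuts: first the C7–O and C8–O bonds (cis‑diol monoacetate ⇒ C7=C8 alkene), then C9–C10 (ring B) and C4–C5 (ring A), which unravels the decalin to all‑E geranylgeranyl diphosphate.
- Enabling feature: C1–C20 form an intact head‑to‑tail tetraprenyl chain (gem‑dimethyl on C4, methyls on C10, C8 and C13, E‑C13=C14, oxygen on C15). The C7–C8 diol of ring B is the oxidised form of the alkene left when the C8 cation, formed as ring B closes, loses H‑7.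
- Forward: geranylgeraniol → chloride → diphosphate; one enzymatic protonative cascade (class 2 diterpene cyclase) closes ring A, then ring B, and leaves C7=C8; then acetylation, Woodward cis‑hydroxylation and selective O‑15 deacetylation.
- Stereochemistry: C5, C9, C10 from the enzyme‑folded E,E,E‑polyene (anti additions, normal series); C7 and C8 from the Woodward sequence (α‑iodonium, diaxial opening, inversion at C7), which gives the β,β‑cis‑diol that osmylation would not; E‑C13=C14 is carried through from geranylgeraniol.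

Key step: step 3

Assumption: the cyclase of step 3 is a recombinant normal‑series (H‑5α, H‑9α, C‑20 β) labda‑7,13E‑dien‑15‑yl diphosphate synthase, a product specificity known among plant class 2 diterpene cyclases; the absolute series of the enzyme used has to be confirmed on compound 5.

**Route**

Step 1
Reactants: 1 (2E,6E,10E)‑geranylgeraniol
Product: 2 (2E,6E,10E)‑geranylgeranyl chloride
Conditions: NCS, Me2S, CH2Cl2, −30 °C to 0 °C
Reagents that add atoms: N‑chlorosuccinimide, O=C1CCC(=O)N1Cl
Why: Corey–Kim chlorination turns the primary allylic alcohol into its alkoxysulfonium salt, which chloride displaces by SN2 without allylic transposition or E/Z scrambling.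

Step 2
Reactants: 2 (2E,6E,10E)‑geranylgeranyl chloride
Product: 3 (2E,6E,10E)‑geranylgeranyl diphosphate (handled as its ammonium salt)
Conditions: (nBu4N)3HP2O7, MeCN, rt; then cation exchange (Dowex 50WX8, NH4+ form) and cellulose chromatography
Reagents that add atoms: tris(tetra‑n‑butylammonium) hydrogen diphosphate, CCCC[N+](CCCC)(CCCC)CCCC.CCCC[N+](CCCC)(CCCC)CCCC.CCCC[N+](CCCC)(CCCC)CCCC.OP(=O)([O-])OP(=O)([O-])[O-]
Why: direct SN2 displacement of the primary allylic chloride by the naked diphosphate anion in acetonitrile is the standard allylic diphosphorylation and keeps the alkene geometry.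

Step 3
Reactants: 3 (2E,6E,10E)‑geranylgeranyl diphosphate
Product: 5 (5S,9S,10S)‑labda‑7,13E‑dien‑15‑ol, via labda‑7,13E‑dien‑15‑yl diphosphate 4 (not isolated)
Conditions: recombinant normal‑series class 2 diterpene cyclase (labda‑7,13E‑dien‑15‑yl diphosphate synthase), MgCl2, HEPES buffer pH 7.4, glycerol, 30 °C; then calf intestinal alkaline phosphatase, pH 8.5, 37 °C; pentane extraction
Reagents that add atoms: none
Why: The catalytic aspartic acid of the cyclase (DxDD motif) protonates the distal alkene of chair–chair‑folded 3 at C3 (labdane numbering); the tertiary C4 cation is captured by C5 of the C5=C10 alkene (ring A, 6‑endo‑trig cation–olefin closure) and the C10 cation by C9 of the C8=C9 alkene (ring B, 6‑endo‑trig, closed last), after which the labd‑13E‑en‑8‑yl cation loses H‑7 to leave the C7=C8 alkene of 4, and the phosphatase then cleaves only P–O bonds so that O‑15 is retained. The closest known reaction type is the protonative cation–olefin polyene cyclization, here in its natural enzymatic form on the native substrate of this cyclase class. C5 and C10 arise by anti addition across the E C5=C10 alkene (trans ring fusion, H‑5 α, C‑20 β) and C9 by anti addition across the E C8=C9 alkene (H‑9 α, side chain β and equatorial), while the absolute sense of all three is imposed by the normal‑series substrate fold in the active site. The step needs initiation only at the distal alkene, termination after two rings, and loss of the proton from C7 and not from C17 or C9 or capture of water. In the substrate the 1,5‑spaced E‑trisubstituted alkenes make every closure Markovnikov and six‑membered and the electron‑poor allylic diphosphate alkene (C13=C14) does not join the cascade, while the position of the active‑site base secures the C7 deprotonation. No small Brønsted or Lewis acid gives this stop point, alkene position and absolute configuration on an unactivated tetraene.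

Step 4
Reactants: 5 (5S,9S,10S)‑labda‑7,13E‑dien‑15‑ol
Product: 6 (5S,9S,10S)‑labda‑7,13E‑dien‑15‑yl acetate
Conditions: Ac2O, pyridine, DMAP (cat.), CH2Cl2, 0 °C to rt
Reagents that add atoms: acetic anhydride, CC(=O)OC(C)=O
Why: DMAP‑catalysed acylation of the primary allylic alcohol is routine, and the acetate both protects O‑15 and deactivates the C13=C14 alkene toward the electrophile of step 5.

Step 5
Reactants: 6 (5S,9S,10S)‑labda‑7,13E‑dien‑15‑yl acetate
Product: 8 (5S,7S,8R,9R,10S)‑7β‑acetoxy‑8β‑hydroxylabd‑13E‑en‑15‑yl acetate, via 7α‑iodo‑8β‑acetoxylabd‑13E‑en‑15‑yl acetate 7 (not isolated)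
Conditions: I2, AgOAc, AcOH, rt, dark; then H2O (wet AcOH), 90 °C
Reagents that add atoms: iodine, II (iodine atom of intermediate 7 only); silver acetate, CC(=O)[O-].[Ag+]; water, O
Why: Woodward cis‑hydroxylation: acetyl hypoiodite forms the iodonium ion reversibly on the open α face of the electron‑rich ring alkene, acetate opens it at tertiary C8 from the β face (Markovnikov and trans‑diaxial, giving 7), silver‑assisted loss of iodide with anti‑periplanar participation of the 8β‑acetate inverts C7 to a β‑cis‑fused 1,3‑dioxolan‑2‑ylium ion, and water opens this through the hemiorthoester to the cis‑hydroxy acetate, in which the acetyl group should settle on the equatorial secondary O‑7 and not on the axial tertiary O‑8 that is 1,3‑syn to the C‑10 methyl, so that C7 (S) and C8 (R) are set on the β face.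

Step 6
Reactants: 8 (5S,7S,8R,9R,10S)‑7β‑acetoxy‑8β‑hydroxylabd‑13E‑en‑15‑yl acetate
Product: 9 (5S,7S,8R,9R,10S)‑7β‑acetoxylabd‑13E‑ene‑8β,15‑diol (CNP0499846.1)
Conditions: immobilised Candida antarctica lipase B, phosphate buffer pH 7.0/MTBE, 30 °C
Reagents that add atoms: none
Why: lipase‑catalysed chemoselective ester hydrolysis should accept the unhindered primary allylic acetate but not the secondary acetate buried between C6 and the quaternary carbinol C8, and the near‑neutral pH should avoid acyl migration to O‑8.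

**Compound list**
1 | (2E,6E,10E)‑geranylgeraniol (3,7,11,15‑tetramethylhexadeca‑2,6,10,14‑tetraen‑1‑ol) | CC(C)=CCC/C(C)=C/CC/C(C)=C/CC/C(C)=C/CO | starting material
2 | (2E,6E,10E)‑geranylgeranyl chloride | CC(C)=CCC/C(C)=C/CC/C(C)=C/CC/C(C)=C/CCl | intermediate
3 | (2E,6E,10E)‑geranylgeranyl diphosphate (drawn as the free acid, handled as the ammonium salt) | CC(C)=CCC/C(C)=C/CC/C(C)=C/CC/C(C)=C/COP(=O)(O)OP(=O)(O)O | intermediate
4 | (5S,9S,10S)‑labda‑7,13E‑dien‑15‑yl diphosphate (H‑5α, H‑9α, C‑20 β; drawn as the free acid) | CC1=CC[C@H]2C(C)(C)CCC[C@]2(C)[C@H]1CC/C(C)=C/COP(=O)(O)OP(=O)(O)O | intermediate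
5 | (5S,9S,10S)‑labda‑7,13E‑dien‑15‑ol | CC1=CC[C@H]2C(C)(C)CCC[C@]2(C)[C@H]1CC/C(C)=C/CO | intermediate
6 | (5S,9S,10S)‑labda‑7,13E‑dien‑15‑yl acetate | CC1=CC[C@H]2C(C)(C)CCC[C@]2(C)[C@H]1CC/C(C)=C/COC(C)=O | intermediate
7 | 7α‑iodo‑8β‑acetoxylabd‑13E‑en‑15‑yl acetate (trans‑diaxial iodoacetate, 8α‑methyl) | I[C@@H]1C[C@H]2C(C)(C)CCC[C@]2(C)[C@@H](CC/C(C)=C/COC(C)=O)[C@@]1(C)OC(C)=O | intermediate
8 | (5S,7S,8R,9R,10S)‑7β‑acetoxy‑8β‑hydroxylabd‑13E‑en‑15‑yl acetate | CC(=O)O[C@H]1C[C@H]2C(C)(C)CCC[C@]2(C)[C@@H](CC/C(C)=C/COC(C)=O)[C@@]1(C)O | intermediate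
9 | (5S,7S,8R,9R,10S)‑7β‑acetoxylabd‑13E‑ene‑8β,15‑diol (CNP0499846.1) | CC(=O)O[C@H]1C[C@H]2C(C)(C)CCC[C@]2(C)[C@@H](CC/C(C)=C/CO)[C@@]1(C)O | target

**Step count**
Total steps: 6. Longest linear sequence: 6 steps (fully linear).

**Steps most likely to fail**

Step 3. The cyclase may turn over slowly (product inhibition, poor expression), or lose regiocontrol in the terminating deprotonation so that exocyclic or tetrasubstituted alkene isomers or water‑captured product form instead of the C7=C8 alkene. The fallback sets out from 3 and comes back to the route at 6. Compound 3 is cyclised with a class 2 diterpene cyclase of the water‑capturing type (copal‑8‑ol diphosphate synthase), which quenches the C8 cation with water and should give (13E)‑8α‑hydroxylabd‑13‑en‑15‑yl diphosphate F1. Alkaline phosphatase in the same pot should give (13E)‑labd‑13‑ene‑8α,15‑diol F2. Ac2O/pyridine should acetylate only the primary alcohol to give (13E)‑8α‑hydroxylabd‑13‑en‑15‑yl acetate F3. Dehydration of the tertiary alcohol (POCl3, pyridine) is expected to give the C7=C8 alkene together with the exocyclic isomer, and 6 is separated on AgNO3‑impregnated silica; regiocontrol is then chemical and weaker, which is the price of this fallback.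

Step 5. Iodoacetoxylation may fail to discriminate between the two alkenes, the tertiary β‑iodo cation may eliminate instead of capturing acetate, or the acetyl group may end on O‑8. The fallback sets out from 6 and comes back at 8.
- mCPBA (CH2Cl2, NaHCO3, 0 °C) should epoxidise the ring alkene from the α face to 7α,8α‑epoxylabd‑13E‑en‑15‑yl acetate F4.
- Aqueous HClO4 in THF should open it trans‑diaxially at C8 to 7α,8β‑dihydroxylabd‑13E‑en‑15‑yl acetate F5.
- Parikh–Doering oxidation (SO3·pyridine, DMSO, Et3N) of the secondary alcohol should give 8β‑hydroxy‑7‑oxolabd‑13E‑en‑15‑yl acetate F6.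
- NaBH4 (MeOH, −20 °C) should deliver hydride axially from the α face to give the equatorial alcohol, 7β,8β‑dihydroxylabd‑13E‑en‑15‑yl acetate F7.
- Ac2O/pyridine/DMAP acetylates only the secondary hydroxyl and gives 8.

Step 6. The lipase may not discriminate between the two acetates, or the 7‑acetate may be lost or migrate with help from the neighbouring 8‑hydroxyl. The fallback sets out from 8 and comes back at 9; it also corrects any acetate regioisomer carried from step 5.
- K2CO3/MeOH removes both acetates to give labd‑13E‑ene‑7β,8β,15‑triol F8.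
- TBSCl/imidazole (DMF, 0 °C) should silylate only the primary allylic alcohol to give 15‑(tert‑butyldimethylsilyloxy)labd‑13E‑ene‑7β,8β‑diol F9.
- Ac2O/pyridine/DMAP acetylates O‑7 (the axial tertiary O‑8 stays free) to give 7β‑acetoxy‑15‑(tert‑butyldimethylsilyloxy)labd‑13E‑en‑8β‑ol F10.
- HF·pyridine in THF removes the silyl group and gives 9.

**Further compounds**
F1 | step 3 | (13E)‑8α‑hydroxylabd‑13‑en‑15‑yl diphosphate (8β‑methyl; drawn as the free acid) | C1C[C@H]2C(C)(C)CCC[C@]2(C)[C@@H](CC/C(C)=C/COP(=O)(O)OP(=O)(O)O)[C@]1(C)O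
F2 | step 3 | (13E)‑labd‑13‑ene‑8α,15‑diol | C1C[C@H]2C(C)(C)CCC[C@]2(C)[C@@H](CC/C(C)=C/CO)[C@]1(C)O
F3 | step 3 | (13E)‑8α‑hydroxylabd‑13‑en‑15‑yl acetate | C1C[C@H]2C(C)(C)CCC[C@]2(C)[C@@H](CC/C(C)=C/COC(C)=O)[C@]1(C)O
F4 | step 5 | 7α,8α‑epoxylabd‑13E‑en‑15‑yl acetate | C[C@]12O[C@@H]2C[C@H]3C(C)(C)CCC[C@]3(C)[C@H]1CC/C(C)=C/COC(C)=O
F5 | step 5 | 7α,8β‑dihydroxylabd‑13E‑en‑15‑yl acetate | O[C@@H]1C[C@H]2C(C)(C)CCC[C@]2(C)[C@@H](CC/C(C)=C/COC(C)=O)[C@@]1(C)O
F6 | step 5 | 8β‑hydroxy‑7‑oxolabd‑13E‑en‑15‑yl acetate | O=C1C[C@H]2C(C)(C)CCC[C@]2(C)[C@@H](CC/C(C)=C/COC(C)=O)[C@@]1(C)O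
F7 | step 5 | 7β,8β‑dihydroxylabd‑13E‑en‑15‑yl acetate | O[C@H]1C[C@H]2C(C)(C)CCC[C@]2(C)[C@@H](CC/C(C)=C/COC(C)=O)[C@@]1(C)O
F8 | step 6 | labd‑13E‑ene‑7β,8β,15‑triol | O[C@H]1C[C@H]2C(C)(C)CCC[C@]2(C)[C@@H](CC/C(C)=C/CO)[C@@]1(C)O
F9 | step 6 | 15‑(tert‑butyldimethylsilyloxy)labd‑13E‑ene‑7β,8β‑diol | O[C@H]1C[C@H]2C(C)(C)CCC[C@]2(C)[C@@H](CC/C(C)=C/CO[Si](C)(C)C(C)(C)C)[C@@]1(C)O
F10 | step 6 | 7β‑acetoxy‑15‑(tert‑butyldimethylsilyloxy)labd‑13E‑en‑8β‑ol | CC(=O)O[C@H]1C[C@H]2C(C)(C)CCC[C@]2(C)[C@@H](CC/C(C)=C/CO[Si](C)(C)C(C)(C)C)[C@@]1(C)O
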